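The vessel was closed, stirred and isothermal, and I filled it twice; the two charges differ in free catalyst.

- red: substrate 1.0 M; partner 1.20 M; free catalyst 1.0 mM; time 10 min
- teal: substrate 1.0 M; partner 1.20 M; free catalyst 3.0 mM; time 10 min

    partner + free catalyst ⇌ catalyst intermediate A (K1 = 23 L mol⁻¹, k1 = 133 L mol⁻¹ min⁻¹)
    catalyst intermediate A → catalyst intermediate B (k2 = 2320 min⁻¹)
    substrate + catalyst intermediate B → catalyst intermediate C (k3 = 387 L mol⁻¹ min⁻¹)
    catalyst intermediate C → free catalyst + target (k4 = 2220 min⁻¹)
    2 partner → self-condensation product (k5 = 0.104 L mol⁻¹ min⁻¹)

- which of these there is most of at the end, counted by the substrate in it, red (catalyst intermediate C / substrate / target)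
- which of these there is most of at the end, counted by the substrate in it, teal (catalyst intermediate C / substrate / target)
- the largest of these amounts at the end, in percent of the substrate charged, red
- the largest of these amounts at the end, in percent of the substrate charged, teal

Partner had two exits, so I followed one quantity, the crossover level: the capture constant times [free catalyst], divided by 2 times the self-condensation constant. This is the [partner] at which capture and self-condensation use partner equally.

In the first instants the catalyst entered the cycle. At charge concentrations, waiting for capture made up 64.4% of a turn, so free catalyst was the resting state. I assumed the free share would climb as partner fell, and used the midpoint between that start and the whole charge, 82.2%.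

That gave a crossover level of 0.526 M for red and 1.58 M for teal. By these levels, reckoned with the midpoint share and not the share at the start, red's partner charge stood above its level and teal's stood below its level; I read that as self-condensation ahead in red and capture ahead in teal.

In the middle, I expected the comparison to drift towards capture: as [partner] falls, self-condensation falls with its square and capture with its first power. The share captured is the crossover level over the sum of that level and [partner].

At the end, integrating that share gave my figures for 10 min:

| | red | teal |
|---|---|---|
| crossover level | 0.526 M | 1.58 M |
| partner left | 0.160 M | 0.0261 M |
| target | 48.5% | 86.6% |
| ceiling at zero partner | 62.5% | 89.2% |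

So I committed to substrate at 51.5% for red and target at 86.6% for teal.

The forecast named substrate at 54% for red and target at 83% for teal, reasoning that “3 mM catalyst captures enough partner to make target dominant”. My red substrate figure was lower than its figure, and my teal target figure was higher than its figure.

Red ended with substrate at 54.0% and teal with target at 83.4%. Substrate and target draw level at 1.13 mM of free catalyst, and red's 1.0 mM lay below that value. Red's reckoned ceiling of 62.5% stood above the 60.2% of target that red held at 100 min. For a neighbour of teal with 0.012 M of free catalyst, the same midpoint share gave a reckoned crossover level of 6.31 M and a reckoned ceiling of 1.10 M, more than the substrate charge. That neighbour of teal ended with 100% target.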